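**Retrosynthetic overview**
- The C12 arm is closed last by cross-metathesis and hydrogenation between a hept-6-enyl arm on the bicyclic core and 4-(hept-6-enyl)phenol (7 + 7 − 2 carbons).
- The quaternary ether carbon C5 is set by adding methyl last, syn to the lactone oxygen, to a lactone-fused oxocarbenium ion made from a methyl ketal.
- Ring B (tetrahydrofuran) is closed by 5-exo-dig addition of the C3a hydroxyl to an internal alkyne.
- Ring A (γ-lactone) comes from Baeyer–Villiger ring expansion of a 3-hydroxy-2,2-disubstituted cyclobutanone: the quaternary carbon shifts from carbon to oxygen with retention. The ketol comes from desymmetrising reduction of a prochiral cyclobutane-1,3-dione.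
- Ring order: bought four-membered ring → ring A by ring expansion → ring B by cycloisomerisation.

Assumption: the cyclobutane-1,3-dione starting material of step 3 is purchasable (sold as its enol tautomer); if it is not, the fallback for step 3 reaches its alkylation product without it.

**Route**

Step 1
Reactants: 1 prop-2-yn-1-ol; 2 6-bromohex-1-ene
Product: 3 non-8-en-2-yn-1-ol
Conditions: n-BuLi (2.1 equiv), THF–DMPU, −78 °C; then 2, −78 °C → rt; H2O
Reagents that add atoms: none
Why: Acetylide alkylation: the dilithium salt of propargyl alcohol reacts with the primary bromide at the acetylide carbon only, the alkoxide being too hard and hindered to compete.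

Step 2
Reactants: 3 non-8-en-2-yn-1-ol
Product: 4 1-bromonon-8-en-2-yne
Conditions: CBr4, PPh3, CH2Cl2, 0 °C
Reagents that add atoms: tetrabromomethane, BrC(Br)(Br)Br
Why: Appel reaction converts the primary propargylic alcohol to the bromide under neutral conditions that leave the alkyne and the terminal alkene untouched.

Step 3
Reactants: 5 2-methylcyclobutane-1,3-dione; 4 1-bromonon-8-en-2-yne
Product: 6 2-methyl-2-(non-8-en-2-yn-1-yl)cyclobutane-1,3-dione
Conditions: K2CO3, MeCN, 40 °C
Reagents that add atoms: none
Why: C-alkylation of a 1,3-diketone: the stabilised enolate of the acidic dione attacks the soft propargylic bromide at carbon, creating the prochiral quaternary carbon.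

Step 4
Reactants: 6 2-methyl-2-(non-8-en-2-yn-1-yl)cyclobutane-1,3-dione
Product: 7 (2S,3S)-3-hydroxy-2-methyl-2-(non-8-en-2-yn-1-yl)cyclobutan-1-one
Conditions: (R)-2-methyl-CBS-oxazaborolidine (20 mol%), catecholborane (1.2 equiv), toluene, −78 °C; pH 7 buffer
Reagents that add atoms: none
Why: Corey–Bakshi–Shibata reduction used as a desymmetrisation: the catalyst fixes the carbinol carbon as S and hydride enters anti to the larger alkynyl arm, so only one enantiotopic carbonyl is reduced, the quaternary carbon becomes S and OH ends cis to the alkynyl arm (the minor trans ketol is removed by chromatography; catecholborane at −78 °C leaves alkene and alkyne alone).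

Step 5
Reactants: 7 (2S,3S)-3-hydroxy-2-methyl-2-(non-8-en-2-yn-1-yl)cyclobutan-1-one
Product: 8 (4S,5S)-4-hydroxy-5-methyl-5-(non-8-en-2-yn-1-yl)dihydrofuran-2(3H)-one
Conditions: H2O2 (30% aq.), AcOH, 0–5 °C
Reagents that add atoms: hydrogen peroxide, OO
Why: Baeyer–Villiger ring expansion: the fully substituted α-carbon migrates from carbon to oxygen in preference to CH2 and with retention, so the strained cyclobutanone becomes the γ-lactone (ring A) and the all-carbon quaternary centre becomes the C6a–O centre of the target; aqueous H2O2/AcOH oxidises cyclobutanones without epoxidising isolated alkenes.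

Step 6
Reactants: 8 (4S,5S)-4-hydroxy-5-methyl-5-(non-8-en-2-yn-1-yl)dihydrofuran-2(3H)-one
Product: 10 (3aS,5S,6aS)-5-(hept-6-en-1-yl)-5,6a-dimethyltetrahydrofuro[3,2-b]furan-2(3H)-one, via methyl ketal 9 (not isolated)
Conditions: Ph3PAuNTf2 (2 mol%), MeOH, rt; evaporate; then AlMe3 (4 equiv), TMSOTf (1.2 equiv), CH2Cl2, −78 → −40 °C
Reagents that add atoms: trimethylaluminium, C[Al](C)C
Why: Proposed new method: the known gold-catalysed 5-exo-dig hydroalkoxylation with methanol addition closes ring B as ketal 9 (cis-fused by necessity); TMSOTf then ionises 9 to a lactone-fused tertiary oxocarbenium ion whose envelope holds the C6a–O bond pseudoaxial and the C6a methyl pseudoequatorial, so AlMe3 (which can also bind the lactone oxygen) delivers methyl by inside attack on the face syn to the lactone oxygen and sets C5 as S with the chain on the convex face; the closest known reaction types are Woerpel-type stereoselective C-glycosylation of five-membered oxocarbenium ions and AlMe3 substitution of ketals, neither yet shown for a quaternary centre on a lactone-fused ion.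

Step 7
Reactants: 11 hepta-1,6-diene; 12 4-iodophenol
Product: 14 4-(hept-6-en-1-yl)phenol, via alkylborane 13 (not isolated)
Conditions: 9-BBN (1.0 equiv), 11 (3 equiv), THF, 0 °C → rt; then 12, Pd(dppf)Cl2 (3 mol%), NaOH (3 M aq.), 65 °C
Reagents that add atoms: none
Why: Anti-Markovnikov hydroboration of one alkene of the excess diene gives a primary alkylborane that undergoes B-alkyl Suzuki–Miyaura coupling with the aryl iodide, the phenol being carried as its phenoxide.

Step 8
Reactants: 10 (3aS,5S,6aS)-5-(hept-6-en-1-yl)-5,6a-dimethyltetrahydrofuro[3,2-b]furan-2(3H)-one; 14 4-(hept-6-en-1-yl)phenol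
Product: 16 (3aS,5S,6aS)-5-[12-(4-hydroxyphenyl)dodecyl]-5,6a-dimethyltetrahydrofuro[3,2-b]furan-2(3H)-one (plakortone N), via alkene 15 (not isolated)
Conditions: second-generation Hoveyda–Grubbs catalyst RuCl2(H2IMes)(=CH-C6H4-2-OiPr) (5 mol%), 14 (3 equiv), CH2Cl2, 40 °C; then Pd/C, H2 (1 atm), EtOAc, rt
Reagents that add atoms: none
Why: Olefin cross-metathesis joins the two terminal alkenes and hydrogenation of the E/Z alkene over Pd/C gives the saturated C12 chain without touching the lactone, the ether, the phenol or any stereocentre.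

**Compound list**

1 | prop-2-yn-1-ol | C#CCO | starting material
2 | 6-bromohex-1-ene | BrCCCCC=C | starting material
3 | non-8-en-2-yn-1-ol | OCC#CCCCCC=C | intermediate
4 | 1-bromonon-8-en-2-yne | BrCC#CCCCCC=C | intermediate
5 | 2-methylcyclobutane-1,3-dione | CC1C(=O)CC1=O | starting material
6 | 2-methyl-2-(non-8-en-2-yn-1-yl)cyclobutane-1,3-dione | CC1(CC#CCCCCC=C)C(=O)CC1=O | intermediate
7 | (2S,3S)-3-hydroxy-2-methyl-2-(non-8-en-2-yn-1-yl)cyclobutan-1-one | C=CCCCCC#CC[C@]1(C)C(=O)C[C@@H]1O | intermediate
8 | (4S,5S)-4-hydroxy-5-methyl-5-(non-8-en-2-yn-1-yl)dihydrofuran-2(3H)-one | C=CCCCCC#CC[C@]1(C)OC(=O)C[C@@H]1O | intermediate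
9 | (3aS,6aS)-5-(hept-6-en-1-yl)-5-methoxy-6a-methyltetrahydrofuro[3,2-b]furan-2(3H)-one (both C5 epimers) | C=CCCCCCC1(OC)C[C@]2(C)OC(=O)C[C@@H]2O1 | intermediate
10 | (3aS,5S,6aS)-5-(hept-6-en-1-yl)-5,6a-dimethyltetrahydrofuro[3,2-b]furan-2(3H)-one | C[C@]1(CCCCCC=C)C[C@]2(C)OC(=O)C[C@@H]2O1 | intermediate
11 | hepta-1,6-diene | C=CCCCC=C | starting material
12 | 4-iodophenol | Oc1ccc(I)cc1 | starting material
13 | 9-(hept-6-en-1-yl)-9-borabicyclo[3.3.1]nonane | C=CCCCCCB1C2CCCC1CCC2 | intermediate
14 | 4-(hept-6-en-1-yl)phenol | C=CCCCCCc1ccc(O)cc1 | intermediate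
15 | (3aS,5S,6aS)-5-[12-(4-hydroxyphenyl)dodec-6-en-1-yl]-5,6a-dimethyltetrahydrofuro[3,2-b]furan-2(3H)-one (E/Z mixture) | C[C@]1(CCCCCC=CCCCCCc2ccc(O)cc2)C[C@]2(C)OC(=O)C[C@@H]2O1 | intermediate
16 | plakortone N, (3aS,5S,6aS)-5-[12-(4-hydroxyphenyl)dodecyl]-5,6a-dimethyltetrahydrofuro[3,2-b]furan-2(3H)-one | C[C@]1(CCCCCCCCCCCCc2ccc(O)cc2)C[C@]2(C)OC(=O)C[C@@H]2O1 | target

**Step count**
- Total: 8 steps (steps 6 and 8 each run two operations in one flask).
- Longest linear sequence: 7 steps (steps 1–6, then 8).

**Three steps most likely to fail**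

Step 3 (C-alkylation of the strained dione). The enolate may alkylate on oxygen, or the 2,2-disubstituted dione may ring-open. The fallback builds the quaternary carbon before the four-membered ring by the known ketene/ethoxyacetylene cycloaddition. It sets out from 4 and returns at 6, and no longer needs 5. The dianion of propanoic acid (LiN(iPr)2, 2 equiv, THF) is alkylated with 4 to give 2-methylundec-10-en-4-ynoic acid F1. Oxalyl chloride converts this to 2-methylundec-10-en-4-ynoyl chloride F2. Et3N then generates methyl(non-8-en-2-yn-1-yl)ketene F3 in the flask, which adds to ethoxyacetylene ([2+2]) to give 3-ethoxy-4-methyl-4-(non-8-en-2-yn-1-yl)cyclobut-2-en-1-one F4. Aqueous HCl in THF hydrolyses the vinylogous ester to 6.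

Step 4 (desymmetrising reduction on a four-membered dione). The ee, or the choice between the two carbonyl groups, may be poor. The fallback separates relative from absolute control by reduction followed by enzymatic kinetic resolution. It sets out from 6 and returns at 7. NaBH4 (0.3 equiv, MeOH, −78 °C) attacks anti to the alkynyl arm and gives racemic cis-3-hydroxy-2-methyl-2-(non-8-en-2-yn-1-yl)cyclobutan-1-one F5. Burkholderia cepacia lipase with vinyl acetate acetylates the (2R,3R)-enantiomer to (1R,2R)-2-methyl-2-(non-8-en-2-yn-1-yl)-3-oxocyclobutyl acetate F6 (Kazlauskas preference). The unreacted alcohol is 7, at most 50%, separated by chromatography.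

Step 6 (the proposed new methylation). Methyl may enter from the convex face, or the oxocarbenium ion may only eliminate to enol ethers. The fallback brings in the two carbon groups in the opposite order, so that the face the nucleophile prefers now carries the chain. It uses the known organocopper–BF3 substitution of a ketal (Normant–Alexakis type), sets out from 5 and returns at 10.
- Alkylation of 5 with propargyl bromide (K2CO3, MeCN) gives 2-methyl-2-(prop-2-yn-1-yl)cyclobutane-1,3-dione F7.
- The reduction of step 4 gives (2S,3S)-3-hydroxy-2-methyl-2-(prop-2-yn-1-yl)cyclobutan-1-one F8.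
- H2O2/AcOH gives (4S,5S)-4-hydroxy-5-methyl-5-(prop-2-yn-1-yl)dihydrofuran-2(3H)-one F9.
- Ph3PAuNTf2 in MeOH gives (3aS,6aS)-5-methoxy-5,6a-dimethyltetrahydrofuro[3,2-b]furan-2(3H)-one F10, in which the C5 methyl comes from the terminal alkyne carbon.
- Hept-6-enylmagnesium bromide (from 7-bromohept-1-ene), CuBr·SMe2 and BF3·OEt2 in Et2O at −78 °C replace the methoxy group by the chain to give 10.

This fallback is chosen only if step 6 shows convex-face delivery; if the facial preference is weak, the C5 epimers of 10 are separated by chromatography.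

**Further compounds**

F1 | step 3 | 2-methylundec-10-en-4-ynoic acid | C=CCCCCC#CCC(C)C(=O)O
F2 | step 3 | 2-methylundec-10-en-4-ynoyl chloride | C=CCCCCC#CCC(C)C(Cl)=O
F3 | step 3 | methyl(non-8-en-2-yn-1-yl)ketene | C=CCCCCC#CCC(C)=C=O
F4 | step 3 | 3-ethoxy-4-methyl-4-(non-8-en-2-yn-1-yl)cyclobut-2-en-1-one (racemic) | CCOC1=CC(=O)C1(C)CC#CCCCCC=C
F5 | step 4 | racemic cis-3-hydroxy-2-methyl-2-(non-8-en-2-yn-1-yl)cyclobutan-1-one (7 and its enantiomer, 1:1) | C=CCCCCC#CC[C@]1(C)C(=O)C[C@@H]1O.C=CCCCCC#CC[C@@]1(C)C(=O)C[C@H]1O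
F6 | step 4 | (1R,2R)-2-methyl-2-(non-8-en-2-yn-1-yl)-3-oxocyclobutyl acetate | C=CCCCCC#CC[C@@]1(C)C(=O)C[C@H]1OC(C)=O
F7 | step 6 | 2-methyl-2-(prop-2-yn-1-yl)cyclobutane-1,3-dione | CC1(CC#C)C(=O)CC1=O
F8 | step 6 | (2S,3S)-3-hydroxy-2-methyl-2-(prop-2-yn-1-yl)cyclobutan-1-one | C#CC[C@]1(C)C(=O)C[C@@H]1O
F9 | step 6 | (4S,5S)-4-hydroxy-5-methyl-5-(prop-2-yn-1-yl)dihydrofuran-2(3H)-one | C#CC[C@]1(C)OC(=O)C[C@@H]1O
F10 | step 6 | (3aS,6aS)-5-methoxy-5,6a-dimethyltetrahydrofuro[3,2-b]furan-2(3H)-one (both C5 epimers) | COC1(C)C[C@]2(C)OC(=O)C[C@@H]2O1
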